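## The problem

The target, (4R)-5,9,14-trimethyl-4-tridecyl-1,5,9,14-tetraazacycloheptadecan-2-one (18), is one 17-membered ring. Ring positions used throughout are N1 (lactam nitrogen), C2 (carbonyl), C3, C4 (stereocenter), N5, N9 and N14; side-chain carbons are primed. A spermine-type chain N5–C3–N9–C4–N14–C3–N1 is bridged at its ends by the three-carbon unit C2(=O)–C3H2–C4H. N1 is a secondary lactam nitrogen, and N5, N9 and N14 are N-methylated tertiary amines. The only stereocenter is C4, which carries N5, the ring C3H2–C2(=O) and an unbranched tridecyl chain. With no second stereocenter nothing in the molecule can relay, so C4 must be set by a catalyst, a reagent or a purchased building block. The ring has no rigid element, so closure must be won against oligomerisation by the reaction design. The three basic amines bind electrophilic metals and Lewis acids. The β-amino amide can lose N5 by retro-Michael elimination under strong base or heat, which would open the ring and erase C4, so late steps must be mild and preferably run on ammonium salts. The enabling feature is the substitution pattern at C4: if C1'–C2' of the side chain is a vinyl group, C4 is the branched terminus of an allylic amine. The N5–C4 bond can then be made by enantioselective allylic amination, and because N5 is a ring atom the same bond closes the macrocycle.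

## Retrosynthesis

**Side chain (18 ⇒ 17 ⇒ 15 + 16).** The tridecyl chain is cut at C1'–C2', read as an alkene, which gives the vinyl lactam 15 and tridec-1-ene (16). A branched-selective allylic amination of a linear carbonate always leaves a vinyl group, so the chain cannot be carried through the key step. Attaching it afterwards by cross-metathesis uses a commodity alkene and leaves the chain length open. The forward reactions need a metathesis that tolerates three amines (they are protonated) and a hydrogenation that neither cleaves the allylic C4–N5 bond nor moves the alkene to C4.

**N-Methyl group (15 ⇒ 13).** The N5–CH3 bond is removed to give the secondary amine 13. This lets a primary amine act as nucleophile in the key step, the best-behaved amine class for iridium allylic amination. It also lets the tetraamine be made symmetrical. The forward step is a reductive methylation.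

**Ring and stereocenter (13 ⇒ 12).** The N5–C4 bond is cut. The neighbouring cut at N1–C2 (lactamisation) would close the ring but leave C4 to be made separately. The N5–C4 cut does both and leads to the achiral, acyclic (E)-allyl methyl carbonate 12 with a terminal primary amine. The forward reaction must attack the substituted allyl terminus (17-membered ring, not the 19-membered linear product), choose one face, distinguish the primary amine from the other three nitrogens, and cyclise rather than oligomerise.

**Amide (12 ⇒ 11 ⇒ 9 + 5).** The N1–C2 amide bond is cut to give the C5 acid 9 and the mono-Boc tetraamine 5. Carrying the future nucleophile as its Boc carbamate through the coupling gives a chromatographable, storable intermediate 11. The amine is released only immediately before the key step, since amine and carbonate should not share a molecule for long.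

**C5 acid (9 ⇒ 8 + 7; 7 ⇒ 6).** The C3=C4 alkene of 9 is cut by cross-metathesis logic into but-3-enoic acid (8) and the symmetrical bis(methyl carbonate) 7, made from (Z)-but-2-ene-1,4-diol (6). This brings in the allylic carbonate and the β,γ-unsaturation in one step and gives mainly the (E)-alkene the iridium catalyst requires.

**Tetraamine (5 ⇒ 4 ⇒ 3 ⇒ 1 + 2).** Statistical mono-protection traces 5 to the symmetrical tetraamine 4. Its two C3 arms come from double cyanoethylation of N,N'-dimethylbutane-1,4-diamine (1) with acrylonitrile (2) and reduction of the dinitrile 3. The statistical step is placed on cheap, recoverable material.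

## Roads not taken

Alternative 1: Here the macrocycle is traced back, through the ring expansion of Alternative 3 and a final N-methylation, to the N-substituted β-lactam A1. A1 is then simplified by removing its carbonyl carbon, which leaves the (R)-2-tridecylaziridine A2 carrying the Boc-protected triamine arm on nitrogen. In the forward step Co2(CO)8 under CO pressure would open A2 at the unsubstituted ring CH2, insert CO and close the azetidinone. The C–N bond at the stereocenter is never broken, so A2 passes its configuration to A1. The merits are atom economy, dependable regiochemistry for 2-alkylaziridines and clean inheritance of configuration. The weak points are these: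
- A2 needs an enantiopure C15 epoxide or amino alcohol, typically from a resolution.
- The arm carries two tertiary amines and a carbamate into a carbonylation established only for simple N-alkylaziridines.
- Pressure equipment is needed.
- A1 is still a four-membered ring, so Boc removal, expansion to A5 and methylation must follow.

Its key step has closer precedent than a 17-membered allylic amination, and the chain is in place from the start, so no late metathesis on a polyamine is needed. Both points favour it. The chosen plan sets against this a stereocenter made by catalysis from achiral material, ring closure in the same step, a shorter sequence and a freely variable chain.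

Alternative 2: The cut is the central C11–C12 bond of the putrescine bridge, read as an alkene. The precursor is the diene A4, an (R)-β-amino amide whose two ends carry N-allyl-N-methylamine groups. With the amines protonated, ring-closing metathesis with (H2IMes)(PCy3)Cl2Ru=CHPh (second-generation Grubbs catalyst) would expel ethylene and give the dehydro macrocycle A3 as an alkene mixture, and hydrogenation would finish the target. The merits are real: macrocyclic ring-closing metathesis is a better-established closure than the key step chosen here, and the final skeleton, with all three N-methyl groups, is reached directly. The weak points are these: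
- The step creates no stereochemistry, so C4 must be bought or made by a separate asymmetric synthesis of a long-chain β-amino acid unit.
- Both reacting alkenes are allylic to ammonium centres and therefore deactivated.
- A3 has two allylic C–N bonds exposed to hydrogenolysis.
- The unsymmetrical precursor A4 needs more linear steps.

Ring closure is safer on this road. The chosen plan also needs a metathesis on an ammonium salt, but only as a cross-coupling with an excess partner, and it creates the stereocenter in the ring-forming event.

Alternative 3: The cut is the lactam bond N1–C2, made by transamidation. The precursor A6 is an (R)-4-tridecylazetidin-2-one bearing the free triamine arm on nitrogen. The terminal primary amine attacks the strained lactam carbonyl, the C2–N bond of the four-membered ring breaks, and the ring opens out to the 17-membered N-demethyl macrocycle A5, which is then N-methylated. The merits are these: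
- Strain release makes the step thermodynamically secure.
- Ring enlargement of N-aminoalkyl β-lactams is established chemistry for polyamine lactams.
- No transition metal meets the polyamine.
- Chain and stereocenter are fixed before the delicate steps.

In precedent and robustness this road is better than the chosen plan. The weak points are these:
- The amine must reach the carbonyl through a large-ring transition state, because the intervening nitrogens are tertiary and cannot relay the acyl group.
- An enantiopure 4-alkyl β-lactam must be supplied, by resolution or auxiliary chemistry.
- The chain length is fixed at the first step.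

The chosen plan sets against this a catalytic asymmetric origin of C4 from achiral commodity materials, ring and stereocenter formed together, and a late alkene handle for varying the chain. It accepts an untested macrocyclisation in exchange.

Key step: step 8

Assumption: the (R,R,R)-configured phosphoramidite is taken to direct the amine to the face of the allyl terminus that gives the (4S)-vinyl lactam, following the usual sense of induction for linear (E)-allyl carbonates. If the sense proves opposite, the (S,S,S)-ligand is used with no other change.

## Route

Step 1
Reactants: 1 N,N'-dimethylbutane-1,4-diamine; 2 acrylonitrile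
Product: 3 3,3'-[butane-1,4-diylbis(methylazanediyl)]dipropanenitrile
Conditions: 2 (2.4 equiv), MeOH, 0 °C → rt
Reagents that add atoms: none
Why: Double aza-Michael addition of the two secondary amines to acrylonitrile; it is clean without catalyst in a protic solvent and cannot over-alkylate because the products are tertiary amines.

Step 2
Reactants: 3 3,3'-[butane-1,4-diylbis(methylazanediyl)]dipropanenitrile
Product: 4 N,N'-bis(3-aminopropyl)-N,N'-dimethylbutane-1,4-diamine
Conditions: H2 (4 bar), Raney Ni, 7 M NH3 in MeOH, rt
Reagents that add atoms: none
Why: Heterogeneous hydrogenation of nitriles to primary amines; ammonia suppresses secondary-amine formation through the intermediate imines, and the low temperature avoids retro-Michael loss of acrylonitrile.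

Step 3
Reactants: 4 N,N'-bis(3-aminopropyl)-N,N'-dimethylbutane-1,4-diamine
Product: 5 tert-butyl N-[3-(methyl{4-[methyl(3-aminopropyl)amino]butyl}amino)propyl]carbamate
Conditions: 4 (3 equiv), Boc2O (1 equiv, slow addition), CH2Cl2, 0 °C → rt; excess 4 recovered from the aqueous wash
Reagents that add atoms: di-tert-butyl dicarbonate, CC(C)(C)OC(=O)OC(=O)OC(C)(C)C
Why: Carbamate (Boc) protection of one of two equivalent primary amines; excess diamine and slow addition favour mono-acylation statistically, and the tertiary amines cannot be acylated.

Step 4
Reactants: 6 (Z)-but-2-ene-1,4-diol
Product: 7 (Z)-but-2-ene-1,4-diyl dimethyl dicarbonate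
Conditions: ClCO2Me (2.5 equiv), pyridine, CH2Cl2, 0 °C → rt
Reagents that add atoms: methyl chloroformate, COC(=O)Cl
Why: O-Acylation of both primary alcohols by a chloroformate with pyridine as base; the alkene geometry of 7 does not matter because that double bond is exchanged in step 5.

Step 5
Reactants: 8 but-3-enoic acid; 7 (Z)-but-2-ene-1,4-diyl dimethyl dicarbonate
Product: 9 (E)-5-[(methoxycarbonyl)oxy]pent-3-enoic acid
Conditions: 7 (3 equiv), (H2IMes)(PCy3)Cl2Ru=CHPh (second-generation Grubbs catalyst, 3 mol%), 1,4-benzoquinone (10 mol%), CH2Cl2, 40 °C
Reagents that add atoms: none
Why: Olefin cross-metathesis of a terminal alkene with an excess of a symmetrical internal alkene; secondary metathesis should enrich the (E)-isomer, benzoquinone intercepts ruthenium hydrides that would move the double bond into conjugation, and acid–base extraction separates 9 from the neutral carbonates.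

Step 6
Reactants: 9 (E)-5-[(methoxycarbonyl)oxy]pent-3-enoic acid; 5 tert-butyl N-[3-(methyl{4-[methyl(3-aminopropyl)amino]butyl}amino)propyl]carbamate
Product: 11 tert-butyl N-{3-[methyl(4-{methyl[3-({(3E)-5-[(methoxycarbonyl)oxy]pent-3-enoyl}amino)propyl]amino}butyl)amino]propyl}carbamate, via benzotriazol-1-yl active ester 10 (not isolated)
Conditions: EDC·HCl, HOBt, CH2Cl2, 0 °C; then 5, 0 °C → rt
Reagents that add atoms: none
Why: Carbodiimide amide coupling through the HOBt ester; no amine base is added and the temperature is kept low so the β,γ-alkene does not move into conjugation and the carbonate is not eliminated, and the primary amine of 5 reacts far faster with the active ester than with the carbonate.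

Step 7
Reactants: 11 tert-butyl N-{3-[methyl(4-{methyl[3-({(3E)-5-[(methoxycarbonyl)oxy]pent-3-enoyl}amino)propyl]amino}butyl)amino]propyl}carbamate
Product: 12 methyl (2E)-5-{[3-(methyl{4-[methyl(3-aminopropyl)amino]butyl}amino)propyl]amino}-5-oxopent-2-en-1-yl carbonate
Conditions: TFA, CH2Cl2, 0 °C → rt; then cold aq. K2CO3, CH2Cl2 extraction, used at once
Reagents that add atoms: none
Why: Acidolysis of the tert-butyl carbamate; the allyl carbonate, alkene and amide are stable to TFA, the trifluoroacetate salt can be stored, and the free base is liberated cold just before step 8 because amine and carbonate now share one molecule.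

Step 8
Reactants: 12 methyl (2E)-5-{[3-(methyl{4-[methyl(3-aminopropyl)amino]butyl}amino)propyl]amino}-5-oxopent-2-en-1-yl carbonate
Product: 13 (4S)-4-ethenyl-9,14-dimethyl-1,5,9,14-tetraazacycloheptadecan-2-one
Conditions: [Ir(cod)Cl]2 (5 mol%), O,O'-[(R)-1,1'-binaphthyl-2,2'-diyl] N,N-bis[(R)-1-phenylethyl]phosphoramidite (10 mol%), pre-activated with n-PrNH2 (THF, 50 °C, volatiles then removed); 12 added by syringe pump over 12 h, THF, 50 °C, final 3 mM
Reagents that add atoms: none
Why: Proposed new method: the monovalent iridium metallacycle formed from [Ir(cod)Cl]2 and the phosphoramidite ionises the (E)-allyl methyl carbonate of 12 to a trivalent allyl iridium species with loss of CO2 and methoxide, and the tethered primary amine attacks the substituted allyl terminus (the future C4) on the face opposite the metal, forming N5–C4 and releasing the catalyst; the closest known reaction type is the branched-selective iridium–phosphoramidite allylic amination, established between separate partners and for closing five- to seven-membered rings, so its use for a 17-membered ring is the untested part. The ring closes in exo mode with respect to the allyl unit: C4 becomes a ring atom and the C1'=C2' vinyl group stays outside, whereas linear attack would give a 19-membered ring with an endocyclic alkene. The configuration at C4 is controlled by the ligand, which fixes the face of the allyl unit bound to iridium and so the face open to the amine, and the (E)-geometry of 12 secures a single syn allyl isomer. Branched over linear selectivity is the intrinsic preference of this catalyst for the substituted terminus. Among the four nitrogens only the primary amine can give a neutral product, since the tertiary amines can add only reversibly and the amide N–H is not nucleophilic without base. Slow addition keeps the stationary concentration of 12 low while the catalyst stays concentrated, which should favour ring closure over oligomers. No base is added, which should limit loss of the acidic C3–H from the allyl intermediate to a dienamide.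

Step 9
Reactants: 13 (4S)-4-ethenyl-9,14-dimethyl-1,5,9,14-tetraazacycloheptadecan-2-one
Product: 15 (4S)-4-ethenyl-5,9,14-trimethyl-1,5,9,14-tetraazacycloheptadecan-2-one, via N5-methylidene iminium ion 14 (not isolated)
Conditions: aq. HCHO (37%), NaBH(OAc)3, AcOH, MeCN, 0 °C → rt
Reagents that add atoms: formaldehyde, C=O
Why: Reductive amination (N-methylation) through the iminium ion; an N,N-aminal between N5 and the amide N1 reopens under the acidic conditions and is drained by reduction, and the vinyl group, the lactam and C4 are untouched.

Step 10
Reactants: 15 (4S)-4-ethenyl-5,9,14-trimethyl-1,5,9,14-tetraazacycloheptadecan-2-one; 16 tridec-1-ene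
Product: 17 (4S)-5,9,14-trimethyl-4-[(E)-tridec-1-en-1-yl]-1,5,9,14-tetraazacycloheptadecan-2-one
Conditions: p-TsOH·H2O (3.1 equiv); 16 (10 equiv), (H2IMes)Cl2Ru=CH(C6H4-2-OiPr) (second-generation Hoveyda–Grubbs catalyst, 10 mol%), 1,4-benzoquinone (20 mol%), CH2Cl2, 40 °C; aq. NaOH work-up
Reagents that add atoms: none
Why: Olefin cross-metathesis on the tris-ammonium salt; full protonation masks the three amines from ruthenium and disfavours alkene migration toward C4, excess 16 drives the cross-coupling, and the alkene geometry is irrelevant because step 11 removes it (the major E isomer is drawn).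

Step 11
Reactants: 17 (4S)-5,9,14-trimethyl-4-[(E)-tridec-1-en-1-yl]-1,5,9,14-tetraazacycloheptadecan-2-one
Product: 18 (4R)-5,9,14-trimethyl-4-tridecyl-1,5,9,14-tetraazacycloheptadecan-2-one
Conditions: H2 (1 atm), PtO2, AcOH/MeOH, rt; aq. NaOH work-up
Reagents that add atoms: none
Why: Heterogeneous hydrogenation of the disubstituted alkene; platinum in acidic medium, with the amines protonated, disfavours both allylic C–N hydrogenolysis and alkene migration to C4, so the spatial arrangement set in step 8 is kept and the descriptor changes from S to R only because the side chain loses CIP priority.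

## Compound list

1 | N,N'-dimethylbutane-1,4-diamine | CNCCCCNC | starting material
2 | acrylonitrile | C=CC#N | starting material
3 | 3,3'-[butane-1,4-diylbis(methylazanediyl)]dipropanenitrile | N#CCCN(C)CCCCN(C)CCC#N | intermediate
4 | N,N'-bis(3-aminopropyl)-N,N'-dimethylbutane-1,4-diamine | NCCCN(C)CCCCN(C)CCCN | intermediate
5 | tert-butyl N-[3-(methyl{4-[methyl(3-aminopropyl)amino]butyl}amino)propyl]carbamate | CC(C)(C)OC(=O)NCCCN(C)CCCCN(C)CCCN | intermediate
6 | (Z)-but-2-ene-1,4-diol | OC/C=C\CO | starting material
7 | (Z)-but-2-ene-1,4-diyl dimethyl dicarbonate | COC(=O)OC/C=C\COC(=O)OC | intermediate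
8 | but-3-enoic acid | C=CCC(=O)O | starting material
9 | (E)-5-[(methoxycarbonyl)oxy]pent-3-enoic acid | COC(=O)OC/C=C/CC(=O)O | intermediate
10 | 1H-benzotriazol-1-yl (E)-5-[(methoxycarbonyl)oxy]pent-3-enoate | COC(=O)OC/C=C/CC(=O)On1nnc2ccccc12 | intermediate
11 | tert-butyl N-{3-[methyl(4-{methyl[3-({(3E)-5-[(methoxycarbonyl)oxy]pent-3-enoyl}amino)propyl]amino}butyl)amino]propyl}carbamate | COC(=O)OC/C=C/CC(=O)NCCCN(C)CCCCN(C)CCCNC(=O)OC(C)(C)C | intermediate
12 | methyl (2E)-5-{[3-(methyl{4-[methyl(3-aminopropyl)amino]butyl}amino)propyl]amino}-5-oxopent-2-en-1-yl carbonate | COC(=O)OC/C=C/CC(=O)NCCCN(C)CCCCN(C)CCCN | intermediate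
13 | (4S)-4-ethenyl-9,14-dimethyl-1,5,9,14-tetraazacycloheptadecan-2-one | C=C[C@@H]1CC(=O)NCCCN(C)CCCCN(C)CCCN1 | intermediate
14 | N5-methylidene iminium ion of 13 | C=C[C@@H]1CC(=O)NCCCN(C)CCCCN(C)CCC[N+]1=C | intermediate
15 | (4S)-4-ethenyl-5,9,14-trimethyl-1,5,9,14-tetraazacycloheptadecan-2-one | C=C[C@@H]1CC(=O)NCCCN(C)CCCCN(C)CCCN1C | intermediate
16 | tridec-1-ene | C=CCCCCCCCCCCC | starting material
17 | (4S)-5,9,14-trimethyl-4-[(E)-tridec-1-en-1-yl]-1,5,9,14-tetraazacycloheptadecan-2-one | CCCCCCCCCCC/C=C/[C@@H]1CC(=O)NCCCN(C)CCCCN(C)CCCN1C | intermediate
18 | (4R)-5,9,14-trimethyl-4-tridecyl-1,5,9,14-tetraazacycloheptadecan-2-one | CCCCCCCCCCCCC[C@@H]1CC(=O)NCCCN(C)CCCCN(C)CCCN1C | target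

## Step count and risks

Total steps: 11. Longest linear sequence: 9 steps (steps 1, 2, 3, 6, 7, 8, 9, 10, 11, from 1). The acid branch (steps 4 and 5) joins at step 6.

**Step 8 (key step).** The most likely failure is that ring closure is outrun. Three processes compete: oligomerisation, sequestration of iridium by the 1,3-diamine units of the substrate, and loss of the acidic C–H next to the allyl unit to give a dienamide. Regio- or enantioselectivity may also erode at the dilution and temperature needed.

The fallback separates C–N bond formation from ring closure and uses known chemistry; it sets out from 7 and 5. Cross-metathesis of commercial methyl but-3-enoate with 7, under the conditions of step 5, should give methyl (E)-5-[(methoxycarbonyl)oxy]pent-3-enoate F1. The same iridium–phosphoramidite catalyst, at ordinary concentration, should aminate F1 with the primary amine of 5 at the branched position to give methyl (3S)-3-{[3-(methyl{4-[methyl(3-{[(tert-butoxy)carbonyl]amino}propyl)amino]butyl}amino)propyl]amino}pent-4-enoate F2. TFA removes the Boc group to give methyl (3S)-3-{[3-(methyl{4-[methyl(3-aminopropyl)amino]butyl}amino)propyl]amino}pent-4-enoate F3. Template macrolactamisation of F3 with Sb(OEt)3 in refluxing benzene, a method used for 13- and 17-membered polyamine lactams, closes N1–C2 and rejoins the route at 13.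

**Step 10.** The ruthenium catalyst may be deactivated by incompletely protonated amines. The alkene next to the quaternised, branched C4–N5 centre may react sluggishly, and the tris-ammonium salt may dissolve poorly.

The fallback moves the metathesis to a carbamate stage and sets out from 13. Boc2O should give tert-butyl (4S)-4-ethenyl-9,14-dimethyl-2-oxo-1,5,9,14-tetraazacycloheptadecane-5-carboxylate F4. Cross-metathesis of F4 with 16, with only N9 and N14 protonated (2 equiv p-TsOH), should give tert-butyl (4S)-9,14-dimethyl-2-oxo-4-[(E)-tridec-1-en-1-yl]-1,5,9,14-tetraazacycloheptadecane-5-carboxylate F5. Hydrogenation over PtO2 gives tert-butyl (4R)-9,14-dimethyl-2-oxo-4-tridecyl-1,5,9,14-tetraazacycloheptadecane-5-carboxylate F6. TFA gives (4R)-9,14-dimethyl-4-tridecyl-1,5,9,14-tetraazacycloheptadecan-2-one F7. Reductive methylation under the conditions of step 9 rejoins the route at 18.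

**Step 5.** The double bond may migrate into conjugation with the carboxyl group, promoted by ruthenium hydrides and the free acid. Incomplete (E)-selectivity would lower the selectivity of step 8.

The fallback keeps the acid masked during metathesis and sets out from 7. Cross-metathesis with commercial tert-butyl but-3-enoate should give tert-butyl (E)-5-[(methoxycarbonyl)oxy]pent-3-enoate F8. F8 can be chromatographed to enrich the (E)-isomer, and TFA cleavage of the tert-butyl ester rejoins the route at 9.

**Step 11.** Hydrogenolysis of the allylic C4–N5 bond, or metal-mediated migration of the alkene to C4 with loss of configuration, may compete with simple saturation.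

The fallback is a metal-free diimide reduction (2-nitrobenzenesulfonyl hydrazide, Et3N, CH2Cl2, rt). It sets out from 17 and arrives directly at 18 with no new compound on the way.

## Further compounds

F1 | step 8 | methyl (E)-5-[(methoxycarbonyl)oxy]pent-3-enoate | COC(=O)C/C=C/COC(=O)OC
F2 | step 8 | methyl (3S)-3-{[3-(methyl{4-[methyl(3-{[(tert-butoxy)carbonyl]amino}propyl)amino]butyl}amino)propyl]amino}pent-4-enoate | C=C[C@H](CC(=O)OC)NCCCN(C)CCCCN(C)CCCNC(=O)OC(C)(C)C
F3 | step 8 | methyl (3S)-3-{[3-(methyl{4-[methyl(3-aminopropyl)amino]butyl}amino)propyl]amino}pent-4-enoate | C=C[C@H](CC(=O)OC)NCCCN(C)CCCCN(C)CCCN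
F4 | step 10 | tert-butyl (4S)-4-ethenyl-9,14-dimethyl-2-oxo-1,5,9,14-tetraazacycloheptadecane-5-carboxylate | C=C[C@@H]1CC(=O)NCCCN(C)CCCCN(C)CCCN1C(=O)OC(C)(C)C
F5 | step 10 | tert-butyl (4S)-9,14-dimethyl-2-oxo-4-[(E)-tridec-1-en-1-yl]-1,5,9,14-tetraazacycloheptadecane-5-carboxylate | CCCCCCCCCCC/C=C/[C@@H]1CC(=O)NCCCN(C)CCCCN(C)CCCN1C(=O)OC(C)(C)C
F6 | step 10 | tert-butyl (4R)-9,14-dimethyl-2-oxo-4-tridecyl-1,5,9,14-tetraazacycloheptadecane-5-carboxylate | CCCCCCCCCCCCC[C@@H]1CC(=O)NCCCN(C)CCCCN(C)CCCN1C(=O)OC(C)(C)C
F7 | step 10 | (4R)-9,14-dimethyl-4-tridecyl-1,5,9,14-tetraazacycloheptadecan-2-one | CCCCCCCCCCCCC[C@@H]1CC(=O)NCCCN(C)CCCCN(C)CCCN1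
F8 | step 5 | tert-butyl (E)-5-[(methoxycarbonyl)oxy]pent-3-enoate | COC(=O)OC/C=C/CC(=O)OC(C)(C)C
F0 | step 11 | none | none
A1 | alternative 1 | tert-butyl {3-[methyl(4-{methyl[3-((R)-2-oxo-4-tridecylazetidin-1-yl)propyl]amino}butyl)amino]propyl}carbamate | CCCCCCCCCCCCC[C@@H]1CC(=O)N1CCCN(C)CCCCN(C)CCCNC(=O)OC(C)(C)C
A2 | alternative 1 | tert-butyl {3-[methyl(4-{methyl[3-((R)-2-tridecylaziridin-1-yl)propyl]amino}butyl)amino]propyl}carbamate | CCCCCCCCCCCCC[C@@H]1CN1CCCN(C)CCCCN(C)CCCNC(=O)OC(C)(C)C
A3 | alternative 2 | (4R)-5,9,14-trimethyl-4-tridecyl-1,5,9,14-tetraazacycloheptadec-11-en-2-one (alkene isomers) | CCCCCCCCCCCCC[C@@H]1CC(=O)NCCCN(C)CC=CCN(C)CCCN1C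
A4 | alternative 2 | (3R)-3-{methyl[3-(methyl(prop-2-en-1-yl)amino)propyl]amino}-N-{3-[methyl(prop-2-en-1-yl)amino]propyl}hexadecanamide | CCCCCCCCCCCCC[C@H](CC(=O)NCCCN(C)CC=C)N(C)CCCN(C)CC=C
A5 | alternative 3 | (4R)-9,14-dimethyl-4-tridecyl-1,5,9,14-tetraazacycloheptadecan-2-one | CCCCCCCCCCCCC[C@@H]1CC(=O)NCCCN(C)CCCCN(C)CCCN1
A6 | alternative 3 | (4R)-1-[3-(methyl{4-[methyl(3-aminopropyl)amino]butyl}amino)propyl]-4-tridecylazetidin-2-one | CCCCCCCCCCCCC[C@@H]1CC(=O)N1CCCN(C)CCCCN(C)CCCN
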